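**Retrosynthetic overview**
1. The target comes from its N,N'-ditosyl derivative. The (E)-alkenyl–indole bond is made last, by hydrozirconation/Negishi coupling of a ring-bound ethynyl group with the same 5-bromoindole that also supplies the other indole half.
2. Cyclohexene ring C is numbered C1 (quaternary), C2 (CH–indolyl), C3=C4 (C4 bears CH3), C5, C6 (CH2 next to C1). It is opened across C5–C6 and C3=C4 into an acyclic aldehyde–acid (C3 = CHO, C6 = CH2CO2H) and an isopropenylphosphonium salt (C4 with its methyl, C5). Forward: decarboxylative radical addition forms C5–C6, then an intramolecular Wittig reaction forms C3=C4.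
3. Enabling feature: C3 and C6 are 1,4-related across the vicinal stereo-pair C2/C1. C1 is quaternary (no β-hydrogen) and carries an ethynyl, not an alkenyl, placeholder, so a C6 radical does not rearrange. The C4 methyl of the ring alkene maps onto the α-methyl of the vinylphosphonium salt.
4. The aldehyde–acid comes from a γ-butyrolactone, a temporary ring absent from the target. C2 is set by Rh-catalysed asymmetric 1,4-arylation of furan-2(5H)-one, C1 by two successive anti alkylations (CH2CO2t-Bu, then CH3). The lactone C=O becomes the ethynyl group and the lactone CH2O becomes CHO.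
5. Ring order: indole (Fischer, made once for both halves), then the temporary lactone, then ring C in the key step.

Key step: step 12

Assumption: 3,3-dimethylpent-4-enal is taken as a purchasable aldehyde (otherwise one Claisen step from prenol and ethyl vinyl ether).
Notation: Ts = 4-methylbenzenesulfonyl; Ar = 3-(2-methylbut-3-en-2-yl)-1-Ts-1H-indol-5-yl.

**Step 1**
Reactants: 1 (4-bromophenyl)hydrazine hydrochloride; 2 3,3-dimethylpent-4-enal
Product: 4 5-bromo-3-(2-methylbut-3-en-2-yl)-1H-indole, via arylhydrazone 3 (not isolated)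
Conditions: EtOH, 23 °C, 1 h; then AcOH, 90 °C
Reagents that add atoms: none
Why: Fischer indole synthesis: the ene-hydrazine of an aldehyde RCH2CHO rearranges ([3,3]) so that R ends at C3 and C2 stays unsubstituted, the para-bromine can only end at C5, and no stereocentre is formed.

**Step 2**
Reactants: 4 5-bromo-3-(2-methylbut-3-en-2-yl)-1H-indole
Product: 5 5-bromo-3-(2-methylbut-3-en-2-yl)-1-Ts-1H-indole (Ar–Br)
Conditions: NaH, TsCl, THF/DMF, 0 → 23 °C
Reagents that add atoms: 4-methylbenzenesulfonyl chloride, Cc1ccc(S(=O)(=O)Cl)cc1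
Why: N-sulfonylation of the indolide; the tosyl group blocks N–H for the enolate steps and later keeps the indole out of the oxidation window of the photocatalyst.

**Step 3**
Reactants: 5 Ar–Br
Product: 8 Ar–B(OH)2, via aryllithium 6 (not isolated), via lithium triisopropoxyborate 7 (not isolated)
Conditions: B(Oi-Pr)3, THF/toluene, −78 °C; n-BuLi added slowly; then 1 M HCl
Reagents that add atoms: triisopropyl borate, CC(C)OB(OC(C)C)OC(C)C; water, O
Why: Bromine–lithium exchange with in situ borate capture should outrun attack at sulfur or C2 deprotonation, and hydrolysis gives the boronic acid.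

**Step 4**
Reactants: 8 Ar–B(OH)2; 9 furan-2(5H)-one
Product: 10 (4R)-4-Ar-oxolan-2-one
Conditions: [RhCl(C2H4)2]2 (2.5 mol%), (R,R)-Ph-bod* (5.5 mol%), KOH (0.3 equiv), dioxane/H2O 10:1, 40 °C
Reagents that add atoms: none
Why: Hayashi–Miyaura asymmetric 1,4-addition of an arylboronic acid to a butenolide; the chiral diene on monovalent rhodium selects the enone face, and by analogy with 2-cyclohexenone the (R,R)-ligand should give the (R)-lactone.

**Step 5**
Reactants: 10 (4R)-4-Ar-oxolan-2-one
Product: 12 tert-butyl 2-[(3S,4R)-4-Ar-2-oxooxolan-3-yl]acetate, via lithium enolate 11 (not isolated)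
Conditions: LiN(SiMe3)2 (1.1 equiv), THF, −78 °C; BrCH2CO2t-Bu, −78 → −40 °C
Reagents that add atoms: tert-butyl bromoacetate, CC(C)(C)OC(=O)CBr
Why: Alkylation of the γ-butyrolactone enolate anti to the C4 aryl group gives the trans product; the configuration at C3 is provisional and is overwritten in step 6.

**Step 6**
Reactants: 12 tert-butyl 2-[(3S,4R)-4-Ar-2-oxooxolan-3-yl]acetate
Product: 14 tert-butyl 2-[(3R,4S)-4-Ar-3-methyl-2-oxooxolan-3-yl]acetate (methyl trans to Ar), via lithium enolate 13 (not isolated)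
Conditions: LiN(SiMe3)2 (1.2 equiv), THF/DMPU, −78 °C; MeI, −78 → −30 °C
Reagents that add atoms: iodomethane, CI
Why: The lactone α-carbon (about five pKa units more acidic than the tert-butyl ester CH2) is enolised again and iodomethane enters anti to the neighbouring aryl group, which sets the quaternary stereocentre with methyl trans and the acetate arm cis to Ar (1,2-induction in a five-membered enolate).

**Step 7**
Reactants: 14 tert-butyl 2-[(3R,4S)-4-Ar-3-methyl-2-oxooxolan-3-yl]acetate
Product: 15 tert-butyl 2-[(3R,4S)-4-Ar-2-hydroxy-3-methyloxolan-3-yl]acetate (lactol; anomer mixture)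
Conditions: i-Bu2AlH (1.1 equiv), CH2Cl2, −78 °C; aq. potassium sodium tartrate
Reagents that add atoms: none
Why: Partial reduction of a γ-lactone to the lactol; the strained lactone is far more electrophilic than the tert-butyl ester, which should survive one equivalent at −78 °C.

**Step 8**
Reactants: 15 lactol
Product: 16 tert-butyl (3R,4S)-4-Ar-3-ethynyl-5-hydroxy-3-methylpentanoate
Conditions: dimethyl (1-diazo-2-oxopropyl)phosphonate, K2CO3, MeOH, 0 → 23 °C
Reagents that add atoms: dimethyl (1-diazo-2-oxopropyl)phosphonate, CC(=O)C(=[N+]=[N-])P(=O)(OC)OC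
Why: Ohira–Bestmann (Seyferth–Gilbert) homologation of the open hydroxy-aldehyde form of the lactol gives the terminal alkyne and frees the primary alcohol; the α-quaternary aldehyde cannot epimerise, and K2CO3/MeOH at room temperature should spare the N-tosylindole and the tert-butyl ester.

**Step 9**
Reactants: 16 tert-butyl (3R,4S)-4-Ar-3-ethynyl-5-hydroxy-3-methylpentanoate
Product: 17 tert-butyl (3R,4S)-4-Ar-3-ethynyl-3-methyl-5-oxopentanoate
Conditions: Dess–Martin periodinane (1.2 equiv), CH2Cl2, 0 → 23 °C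
Reagents that add atoms: none
Why: Dess–Martin oxidation is fast and non-basic, so the α-aryl aldehyde should form without enolisation of the stereocentre next to the quaternary carbon.

**Step 10**
Reactants: 17 tert-butyl (3R,4S)-4-Ar-3-ethynyl-3-methyl-5-oxopentanoate
Product: 18 (3R,4S)-4-Ar-3-ethynyl-3-methyl-5-oxopentanoic acid
Conditions: CF3CO2H/CH2Cl2 1:4, 0 °C; toluene azeotrope; used directly
Reagents that add atoms: none
Why: Acidolysis of the tert-butyl ester with loss of isobutene; the free acid should rest largely as the cyclic hemiacylal with the aldehyde, which shields the α-aryl stereocentre, and the N-tosylindole and monosubstituted alkene tolerate cold CF3CO2H.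

**Step 11**
Reactants: 19 2-bromopropene; 20 triphenylphosphine
Product: 21 triphenyl(prop-1-en-2-yl)phosphonium bromide
Conditions: Pd(PPh3)4 (2 mol%), PhCN, 100 °C, sealed tube
Reagents that add atoms: none
Why: Palladium-catalysed P–C coupling of an alkenyl bromide with a triarylphosphine (oxidative addition to zerovalent palladium, then reductive elimination of the phosphonium salt).

**Step 12**
Reactants: 18 (3R,4S)-4-Ar-3-ethynyl-3-methyl-5-oxopentanoic acid; 21 triphenyl(prop-1-en-2-yl)phosphonium bromide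
Product: 26 5-[(1S,6R)-6-ethynyl-3,6-dimethylcyclohex-2-en-1-yl]-3-(2-methylbut-3-en-2-yl)-1-Ts-1H-indole, via cesium carboxylate 22 (not isolated), via primary alkyl radical 23 (not isolated), via phosphonio radical 24 (not isolated), via phosphonium ylide 25 (not isolated)
Conditions: Cs2CO3 (0.55 equiv), 21 (1.5 equiv), 4CzIPN [2,4,5,6-tetrakis(carbazol-9-yl)isophthalonitrile] (3 mol%), 4 Å sieves, DMF (0.03 M), blue LEDs (456 nm), 25 °C, N2
Reagents that add atoms: none
Why: Proposed new method: The cesium carboxylate 22 should be oxidised by photoexcited 4CzIPN and lose CO2 to give the primary radical 23, which adds to the CH2 terminus of the electron-poor alkene of 21 to form C5–C6 (a union of two formally electrophilic carbons made possible by the radical), and the adduct radical 24 is then reduced by the 4CzIPN radical anion to the non-stabilised ylide 25 (redox-neutral radical–polar crossover that generates no proton source), which olefinates the aldehyde intramolecularly to form C3=C4 with loss of Ph3PO. The closest known reaction types are the photoredox decarboxylative Giese addition with radical–polar crossover (carbanion capture after addition to acrylates or vinyl boronates) and the Schweizer annulation, in which a nucleophile adds to a vinylphosphonium salt and the resulting ylide closes a ring by Wittig reaction. Ring C is the only ring closed, by 6-exo-trig attack of the ylide carbon on the aldehyde, and the ring fixes the geometry of the trisubstituted alkene. No stereocentre is created; C1 and C2 are carried through from 18. The radical must be captured before it rearranges, which the quaternary C1 (no β-hydrogen) and its ethynyl rather than alkenyl substituent (very slow 1,2-shift) secure, and the ylide must reach the aldehyde before it can deprotonate the α-aryl position, which the six-membered geometry, the gem-disubstitution at C1 and the absence of base beyond the carboxylate secure. The N-tosyl groups keep the indole out of an unproductive electron-transfer cycle with the photocatalyst, and the alkyne and tert-prenyl alkene are poor acceptors for a nucleophilic alkyl radical compared with the phosphonium-activated alkene.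

**Step 13**
Reactants: 26 cyclohexenyl alkyne; 5 Ar–Br
Product: 29 N,N'-ditosyl derivative of the target, via alkenylzirconocene chloride 27 (not isolated), via alkenylzinc chloride 28 (not isolated)
Conditions: Cp2Zr(H)Cl (1.2 equiv), THF, 0 → 23 °C; ZnCl2 (1.3 equiv); then 5, Pd(PPh3)4 (5 mol%), 50 °C
Reagents that add atoms: none
Why: Hydrozirconation (syn, anti-Markovnikov; the terminal alkyne should react faster than the hindered vinyl groups) gives the (E)-alkenylzirconium, which after transmetalation to zinc undergoes Negishi coupling with retention and so fixes the (E)-alkene.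

**Step 14**
Reactants: 29 N,N'-ditosyl derivative of the target
Product: 30 5-[(E)-2-{(1S,2R)-1,4-dimethyl-2-[3-(2-methylbut-3-en-2-yl)-1H-indol-5-yl]cyclohex-3-en-1-yl}ethenyl]-3-(2-methylbut-3-en-2-yl)-1H-indole (target)
Conditions: Bu4NF (8 equiv), THF, 65 °C; aqueous work-up
Reagents that add atoms: none
Why: Fluoride-mediated cleavage of N-sulfonyl indoles (attack at sulfur, indolide as leaving group) should remove both tosyl groups under non-acidic conditions that leave the alkenes and both stereocentres untouched.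

**Compound list**
1 | (4-bromophenyl)hydrazine hydrochloride | NNc1ccc(Br)cc1.Cl | starting material
2 | 3,3-dimethylpent-4-enal | C=CC(C)(C)CC=O | starting material
3 | (E)-1-(4-bromophenyl)-2-(3,3-dimethylpent-4-en-1-ylidene)hydrazine | C=CC(C)(C)C/C=N/Nc1ccc(Br)cc1 | intermediate
4 | 5-bromo-3-(2-methylbut-3-en-2-yl)-1H-indole | C=CC(C)(C)c1c[nH]c2ccc(Br)cc12 | intermediate
5 | 5-bromo-3-(2-methylbut-3-en-2-yl)-1-Ts-1H-indole (Ar–Br) | C=CC(C)(C)c1cn(S(=O)(=O)c2ccc(C)cc2)c2ccc(Br)cc12 | intermediate
6 | aryllithium Ar–Li | C=CC(C)(C)c1cn(S(=O)(=O)c2ccc(C)cc2)c2ccc([Li])cc12 | intermediate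
7 | lithium Ar-triisopropoxyborate | C=CC(C)(C)c1cn(S(=O)(=O)c2ccc(C)cc2)c2ccc([B-](OC(C)C)(OC(C)C)OC(C)C)cc12.[Li+] | intermediate
8 | Ar–B(OH)2, [3-(2-methylbut-3-en-2-yl)-1-Ts-1H-indol-5-yl]boronic acid | C=CC(C)(C)c1cn(S(=O)(=O)c2ccc(C)cc2)c2ccc(B(O)O)cc12 | intermediate
9 | furan-2(5H)-one | O=C1C=CCO1 | starting material
10 | (4R)-4-Ar-oxolan-2-one | O=C1C[C@H](c2ccc3n(S(=O)(=O)c4ccc(C)cc4)cc(C(C)(C)C=C)c3c2)CO1 | intermediate
11 | lithium enolate of 10 | [Li+].[O-]C1=C[C@H](c2ccc3n(S(=O)(=O)c4ccc(C)cc4)cc(C(C)(C)C=C)c3c2)CO1 | intermediate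
12 | tert-butyl 2-[(3S,4R)-4-Ar-2-oxooxolan-3-yl]acetate (trans) | O=C1[C@@H](CC(=O)OC(C)(C)C)[C@H](c2ccc3n(S(=O)(=O)c4ccc(C)cc4)cc(C(C)(C)C=C)c3c2)CO1 | intermediate
13 | lithium enolate of 12 | [Li+].[O-]C1=C(CC(=O)OC(C)(C)C)[C@H](c2ccc3n(S(=O)(=O)c4ccc(C)cc4)cc(C(C)(C)C=C)c3c2)CO1 | intermediate
14 | tert-butyl 2-[(3R,4S)-4-Ar-3-methyl-2-oxooxolan-3-yl]acetate (methyl trans to Ar) | O=C1[C@](C)(CC(=O)OC(C)(C)C)[C@H](c2ccc3n(S(=O)(=O)c4ccc(C)cc4)cc(C(C)(C)C=C)c3c2)CO1 | intermediate
15 | tert-butyl 2-[(3R,4S)-4-Ar-2-hydroxy-3-methyloxolan-3-yl]acetate (anomer mixture) | OC1[C@](C)(CC(=O)OC(C)(C)C)[C@H](c2ccc3n(S(=O)(=O)c4ccc(C)cc4)cc(C(C)(C)C=C)c3c2)CO1 | intermediate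
16 | tert-butyl (3R,4S)-4-Ar-3-ethynyl-5-hydroxy-3-methylpentanoate | C#C[C@](C)(CC(=O)OC(C)(C)C)[C@H](c1ccc2n(S(=O)(=O)c3ccc(C)cc3)cc(C(C)(C)C=C)c2c1)CO | intermediate
17 | tert-butyl (3R,4S)-4-Ar-3-ethynyl-3-methyl-5-oxopentanoate | C#C[C@](C)(CC(=O)OC(C)(C)C)[C@H](c1ccc2n(S(=O)(=O)c3ccc(C)cc3)cc(C(C)(C)C=C)c2c1)C=O | intermediate
18 | (3R,4S)-4-Ar-3-ethynyl-3-methyl-5-oxopentanoic acid | C#C[C@](C)(CC(=O)O)[C@H](c1ccc2n(S(=O)(=O)c3ccc(C)cc3)cc(C(C)(C)C=C)c2c1)C=O | intermediate
19 | 2-bromopropene | C=C(C)Br | starting material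
20 | triphenylphosphine | c1ccc(P(c2ccccc2)c2ccccc2)cc1 | starting material
21 | triphenyl(prop-1-en-2-yl)phosphonium bromide | C=C(C)[P+](c1ccccc1)(c1ccccc1)c1ccccc1.[Br-] | intermediate
22 | cesium salt of 18 | C#C[C@](C)(CC(=O)[O-])[C@H](c1ccc2n(S(=O)(=O)c3ccc(C)cc3)cc(C(C)(C)C=C)c2c1)C=O.[Cs+] | intermediate
23 | primary alkyl radical from 22 after loss of CO2 | C#C[C@](C)([CH2])[C@H](c1ccc2n(S(=O)(=O)c3ccc(C)cc3)cc(C(C)(C)C=C)c2c1)C=O | intermediate
24 | α-phosphonio radical (adduct of 23 to 21) | C#C[C@](C)(CC[C](C)[P+](c1ccccc1)(c1ccccc1)c1ccccc1)[C@H](c1ccc2n(S(=O)(=O)c3ccc(C)cc3)cc(C(C)(C)C=C)c2c1)C=O.[Br-] | intermediate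
25 | phosphonium ylide | C#C[C@](C)(CCC(C)=P(c1ccccc1)(c1ccccc1)c1ccccc1)[C@H](c1ccc2n(S(=O)(=O)c3ccc(C)cc3)cc(C(C)(C)C=C)c2c1)C=O | intermediate
26 | 5-[(1S,6R)-6-ethynyl-3,6-dimethylcyclohex-2-en-1-yl]-3-(2-methylbut-3-en-2-yl)-1-Ts-1H-indole | C#C[C@]1(C)CCC(C)=C[C@H]1c1ccc2n(S(=O)(=O)c3ccc(C)cc3)cc(C(C)(C)C=C)c2c1 | intermediate
27 | (E)-alkenylzirconocene chloride from 26 | Cl[Zr](/C=C/[C@]1(C)CCC(C)=C[C@H]1c1ccc2n(S(=O)(=O)c3ccc(C)cc3)cc(C(C)(C)C=C)c2c1)(C1C=CC=C1)C1C=CC=C1 | intermediate
28 | (E)-alkenylzinc chloride | Cl[Zn]/C=C/[C@]1(C)CCC(C)=C[C@H]1c1ccc2n(S(=O)(=O)c3ccc(C)cc3)cc(C(C)(C)C=C)c2c1 | intermediate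
29 | N,N'-ditosyl derivative of the target, (1S,2R) ring, (E)-alkene | C=CC(C)(C)c1cn(S(=O)(=O)c2ccc(C)cc2)c2ccc(/C=C/[C@]3(C)CCC(C)=C[C@H]3c3ccc4n(S(=O)(=O)c5ccc(C)cc5)cc(C(C)(C)C=C)c4c3)cc12 | intermediate
30 | 5-[(E)-2-{(1S,2R)-1,4-dimethyl-2-[3-(2-methylbut-3-en-2-yl)-1H-indol-5-yl]cyclohex-3-en-1-yl}ethenyl]-3-(2-methylbut-3-en-2-yl)-1H-indole | C=CC(C)(C)c1c[nH]c2ccc(/C=C/[C@]3(C)CCC(C)=C[C@H]3c3ccc4[nH]cc(C(C)(C)C=C)c4c3)cc12 | target

**Step count and risks**
Total: 14 steps. Longest linear sequence: 13 steps (steps 1–10, 12, 13, 14); step 11 is a one-step side branch.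

Step 12 (proposed new method). What may go wrong: inefficient oxidation of the primary carboxylate, quenching of the ylide before ring closure, or epimerisation at the α-aryl aldehyde carbon while the cascade is slow. The fallback uses known chemistry, sets out from 17 and comes back at 26. Isopropenylmagnesium bromide (CeCl3, THF, −78 → 23 °C) adds to the aldehyde and the alkoxide lactonises onto the tert-butyl ester to give the 6-isopropenyl δ-lactone F1 (carbinol configuration irrelevant). Soft enolisation (t-BuMe2SiOTf, Et3N, benzene, 23 → 80 °C) then triggers an Ireland–Claisen ring contraction through a boat transition state, which forms the C5–C6 bond and the C3=C4 alkene and gives, after hydrolysis, the ring-contracted acid F2. The surplus carboxyl group is removed through the Barton ester F3 (N-hydroxypyridine-2-thione, DCC; t-BuSH, visible light) to give 26.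

Step 13. What may go wrong: competing hydrozirconation of the two terminal vinyl groups, or slow transmetalation and coupling at the hindered alkenyl metal. The fallback sets out from 26 and comes back at 29. Sonogashira coupling of 26 with 5 (PdCl2(PPh3)2, CuI, Et3N, 60 °C) gives the internal alkyne F4. Ruthenium-catalysed trans-hydrosilylation ([Cp*Ru(MeCN)3]PF6, (EtO)3SiH, CH2Cl2) gives the (Z)-alkenylsilane F5 (regioisomers tolerated), and protodesilylation (CuI, Bu4NF, THF, 23 °C) gives 29.

Step 4. What may go wrong: low turnover with the five-membered lactone acceptor and protodeboronation of the boronic acid. The fallback sets out from 8 and comes back at 10. Suzuki coupling of 8 with 4-bromofuran-2(5H)-one (PdCl2(dppf), K3PO4, THF/H2O) gives the butenolide F6. Asymmetric copper hydride 1,4-reduction (CuCl, NaOt-Bu, the p-Tol-BINAP enantiomer that leads to the R lactone, polymethylhydrosiloxane, t-BuOH, toluene) then gives 10.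

**Further compounds**
F1 | step 12 | 5-Ar-4-ethynyl-4-methyl-6-(prop-1-en-2-yl)oxan-2-one (C4, C5 as in 17; C6 mixture) | O=C1C[C@@](C)(C#C)[C@H](c2ccc3n(S(=O)(=O)c4ccc(C)cc4)cc(C(C)(C)C=C)c3c2)C(C(C)=C)O1
F2 | step 12 | 3-Ar-2-ethynyl-2,5-dimethylcyclohex-4-ene-1-carboxylic acid (C1 mixture) | C#C[C@]1(C)C(C(=O)O)CC(C)=C[C@H]1c1ccc2n(S(=O)(=O)c3ccc(C)cc3)cc(C(C)(C)C=C)c2c1
F3 | step 12 | 2-thioxopyridin-1(2H)-yl ester of F2 (Barton ester) | C#C[C@]1(C)C(C(=O)On2ccccc2=S)CC(C)=C[C@H]1c1ccc2n(S(=O)(=O)c3ccc(C)cc3)cc(C(C)(C)C=C)c2c1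
F4 | step 13 | alkyne analogue of 29 (C≡C in place of CH=CH) | C=CC(C)(C)c1cn(S(=O)(=O)c2ccc(C)cc2)c2ccc(C#C[C@]3(C)CCC(C)=C[C@H]3c3ccc4n(S(=O)(=O)c5ccc(C)cc5)cc(C(C)(C)C=C)c4c3)cc12
F5 | step 13 | (Z)-alkenyl(triethoxy)silane from trans-hydrosilylation of F4 (silicon on the indole-bearing carbon shown) | C=CC(C)(C)c1cn(S(=O)(=O)c2ccc(C)cc2)c2ccc(/C([Si](OCC)(OCC)OCC)=C/[C@]3(C)CCC(C)=C[C@H]3c3ccc4n(S(=O)(=O)c5ccc(C)cc5)cc(C(C)(C)C=C)c4c3)cc12
F6 | step 4 | 4-Ar-furan-2(5H)-one | O=C1C=C(c2ccc3n(S(=O)(=O)c4ccc(C)cc4)cc(C(C)(C)C=C)c3c2)CO1
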